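**Retrosynthetic overview**

- The target is the threo (7S,8S) guaiacylglycerol 8-O-4′ ether of syringic acid. The last operations are saponification of the ring B ester, removal of two silyl groups and reduction of a C7 ketone under 1,2-induction from C8.
- The strategy rests on ring A: C1 carries the C7 side chain, C3 carries OMe, C4 carries OH, and C2, C5 and C6 are CH. This is the pattern written by a 1-amino-2-methoxy-3-siloxybutadiene adding to a terminal ynone whose carbonyl carbon is C7.
- Key disconnection: the C1–C2 and C5–C6 bonds of ring A (Diels–Alder), followed by loss of dimethylamine. Ring B is bought as methyl syringate, so ring A is the only ring formed (step 8).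
- Ynone: the C7–alkyne bond comes from a Weinreb amide and ethynylmagnesium bromide; the C8–O4′ bond comes from Mitsunobu inversion of a D-glycerate-derived carbinol with methyl syringate. The diene comes from methoxyacetone in two steps.
- Stereochemistry: C8 from the chiral pool (inverted once), C7 by Felkin–Anh reduction.

Key step: step 8

Remark: neolignan numbering is used (C7 benzylic carbinol carbon, C8 aryloxy-bearing carbon, C9 the CH2OH carbon; ring A the guaiacyl ring, ring B the syringate ring); the given SMILES corresponds to the (7S,8S) threo isomer.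

**Route**

Step 1
Reactants: 1 methoxyacetone; 2 N,N-dimethylformamide dimethyl acetal
Product: 3 (3Z)-4-(dimethylamino)-3-methoxybut-3-en-2-one
Conditions: neat, 90 °C, MeOH distilled off; vacuum distillation
Reagents that add atoms: none
Why: Enaminone condensation of a ketone with an amide acetal, in which the CH2 flanked by carbonyl and methoxy is the more readily enolised site, so condensation there with loss of two MeOH should give the push–pull enaminone with NMe2 trans to acetyl, any methyl-side regioisomer being removed in the distillation.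

Step 2
Reactants: 3 (3Z)-4-(dimethylamino)-3-methoxybut-3-en-2-one
Product: 5 (1Z)-3-[(tert-butyldimethylsilyl)oxy]-2-methoxy-N,N-dimethylbuta-1,3-dien-1-amine, via potassium dienolate 4 (not isolated)
Conditions: KN(SiMe3)2, THF, −78 °C; then TBSCl, −78 °C → rt; filtration under N2, bulb-to-bulb distillation
Reagents that add atoms: tert-butyldimethylsilyl chloride, CC(C)(C)[Si](C)(C)Cl
Why: Kinetic deprotonation of the only enolisable position (the acetyl CH3) of the vinylogous amide and O-silylation of the dienolate is the standard preparation of 1-amino-3-siloxybutadienes, and the C1=C2 geometry (NMe2 trans to C3) is carried over unchanged.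

Step 3
Reactants: 6 methyl (4R)-2,2-dimethyl-1,3-dioxolane-4-carboxylate
Product: 7 (4R)-N-methoxy-N,2,2-trimethyl-1,3-dioxolane-4-carboxamide
Conditions: MeNH(OMe)·HCl, i-PrMgCl, THF, −20 °C
Reagents that add atoms: N,O-dimethylhydroxylamine hydrochloride, CNOC.Cl
Why: Direct ester-to-Weinreb-amide aminolysis by the chloromagnesium amide formed in the flask should proceed at −20 °C without enolising the acetonide-locked α-alkoxy centre, and doing it first means the ring B methyl ester never has to be told apart from an aliphatic ester.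

Step 4
Reactants: 7 (4R)-N-methoxy-N,2,2-trimethyl-1,3-dioxolane-4-carboxamide
Product: 8 (2R)-2,3-dihydroxy-N-methoxy-N-methylpropanamide
Conditions: TsOH·H2O (cat.), MeOH, rt; solid NaHCO3, filter, concentrate
Reagents that add atoms: none
Why: Acid-catalysed transketalisation to methanol (acetonide methanolysis) should free the 1,2-diol while the Weinreb amide and the stereocentre are untouched by catalytic sulfonic acid at room temperature.

Step 5
Reactants: 8 (2R)-2,3-dihydroxy-N-methoxy-N-methylpropanamide
Product: 9 (2R)-3-[(tert-butyldimethylsilyl)oxy]-2-hydroxy-N-methoxy-N-methylpropanamide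
Conditions: TBSCl (1.05 equiv), imidazole, CH2Cl2, 0 °C
Reagents that add atoms: tert-butyldimethylsilyl chloride, CC(C)(C)[Si](C)(C)Cl
Why: Selective silylation of the primary hydroxyl is expected because the secondary α-hydroxy group is more hindered and hydrogen-bonded to the amide carbonyl.

Step 6
Reactants: 9 (2R)-3-[(tert-butyldimethylsilyl)oxy]-2-hydroxy-N-methoxy-N-methylpropanamide; 10 methyl syringate (methyl 4-hydroxy-3,5-dimethoxybenzoate)
Product: 11 methyl 4-{[(2S)-3-[(tert-butyldimethylsilyl)oxy]-1-[methoxy(methyl)amino]-1-oxopropan-2-yl]oxy}-3,5-dimethoxybenzoate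
Conditions: PPh3, DIAD, THF, 0 °C → rt
Reagents that add atoms: none
Why: Mitsunobu etherification, in which the acidic para-ester phenol displaces the oxyphosphonium of the carbonyl-activated secondary carbinol by SN2 with inversion, turning the (R)-carbinol into the (S)-aryl ether that becomes C8.

Step 7
Reactants: 11 methyl 4-{[(2S)-3-[(tert-butyldimethylsilyl)oxy]-1-[methoxy(methyl)amino]-1-oxopropan-2-yl]oxy}-3,5-dimethoxybenzoate
Product: 13 methyl 4-{[(2S)-1-[(tert-butyldimethylsilyl)oxy]-3-oxopent-4-yn-2-yl]oxy}-3,5-dimethoxybenzoate, via magnesium hemiaminal 12 (not isolated)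
Conditions: HC≡CMgBr, THF, −20 → 0 °C; inverse quench into cold aqueous citric acid; used promptly
Reagents that add atoms: ethynylmagnesium bromide, C#C[Mg]Br
Why: Weinreb ketone synthesis, in which the weakly nucleophilic alkynyl Grignard reagent adds once to the chelating amide and should leave the electron-rich benzoate alone below 0 °C, while the acidic inverse quench collapses the chelate and protonates MeNHOMe so that it cannot add to the ynone.

Step 8
Reactants: 5 (1Z)-3-[(tert-butyldimethylsilyl)oxy]-2-methoxy-N,N-dimethylbuta-1,3-dien-1-amine; 13 methyl 4-{[(2S)-1-[(tert-butyldimethylsilyl)oxy]-3-oxopent-4-yn-2-yl]oxy}-3,5-dimethoxybenzoate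
Product: 15 methyl 4-{[(2S)-3-[(tert-butyldimethylsilyl)oxy]-1-{4-[(tert-butyldimethylsilyl)oxy]-3-methoxyphenyl}-1-oxopropan-2-yl]oxy}-3,5-dimethoxybenzoate, via aminocyclohexadiene cycloadduct 14 (not isolated)
Conditions: 5 (1.5 equiv), toluene, −20 °C → rt; then AcOH, 0 °C → rt
Reagents that add atoms: none
Why: The electron-rich diene 5 (HOMO raised by NMe2 at C1 and OSi at C3, largest coefficient at the unsubstituted CH2 terminus) and the electron-poor terminal ynone 13 should combine in a concerted but strongly asynchronous Diels–Alder reaction in which the diene CH2 bonds to the alkyne CH (ring A C5–C6) and the amino-bearing carbon bonds to the acyl-bearing carbon (ring A C1–C2), giving the 1,4-cyclohexadiene 14. The closest known reaction type is the cycloaddition of 1-amino-3-siloxy- and 1-methoxy-3-siloxybutadienes to acetylenic ketones and esters followed by loss of amine or methanol to give para-oxygenated aryl carbonyl compounds, the 2-methoxy group being an additional spectator donor on that diene class. Ring A is closed in intermolecular (4+2) mode with both σ-bonds formed suprafacially in one step (in the stepwise limit the second bond would close by 6-exo-trig attack of the allenolate on the vinylogous iminium), and acetic acid then protonates nitrogen so that dimethylamine leaves together with a C5 proton in a 1,4-elimination driven by aromatisation, which places OMe on C3 and OSi on C4. No stereocentre is created in the product, since the aminated sp3 carbon of 14 is destroyed and C8 is only carried through. The step needs one regiochemical orientation, secured by the matched polarisation of the partners (nucleophilic diene terminus to the ynone β-carbon), and retention at the enolisable C8, secured by metal- and base-free conditions near room temperature, by excess diene so that no ynone remains when amine is released, and by removing the amine with weak acid and not with base.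

Step 9
Reactants: 15 methyl 4-{[(2S)-3-[(tert-butyldimethylsilyl)oxy]-1-{4-[(tert-butyldimethylsilyl)oxy]-3-methoxyphenyl}-1-oxopropan-2-yl]oxy}-3,5-dimethoxybenzoate
Product: 16 methyl 4-{[(1S,2S)-3-[(tert-butyldimethylsilyl)oxy]-1-{4-[(tert-butyldimethylsilyl)oxy]-3-methoxyphenyl}-1-hydroxypropan-2-yl]oxy}-3,5-dimethoxybenzoate
Conditions: LiBH(s-Bu)3, THF, −78 °C; MeOH then aqueous NH4Cl; chromatography
Reagents that add atoms: none
Why: Felkin–Anh (polar model) 1,2-induction, in which the bulky non-chelating hydride attacks the ketone anti to the C8–OAr bond and past the C8 hydrogen, should set C7 as (S) and give the syn (threo, 7S,8S) carbinol, while the methyl ester is not reduced by this reagent at −78 °C.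

Step 10
Reactants: 16 methyl 4-{[(1S,2S)-3-[(tert-butyldimethylsilyl)oxy]-1-{4-[(tert-butyldimethylsilyl)oxy]-3-methoxyphenyl}-1-hydroxypropan-2-yl]oxy}-3,5-dimethoxybenzoate
Product: 17 methyl 4-{[(1S,2S)-1,3-dihydroxy-1-(4-hydroxy-3-methoxyphenyl)propan-2-yl]oxy}-3,5-dimethoxybenzoate
Conditions: Bu4NF, AcOH, THF, 0 °C → rt
Reagents that add atoms: none
Why: Fluoride-mediated desilylation should cleave both the aryl and the primary silyl ether, and the acetic acid buffer keeps the freed p-hydroxybenzyl alcohol from quinone-methide formation and the methyl ester from premature hydrolysis.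

Step 11
Reactants: 17 methyl 4-{[(1S,2S)-1,3-dihydroxy-1-(4-hydroxy-3-methoxyphenyl)propan-2-yl]oxy}-3,5-dimethoxybenzoate
Product: 19 4-{[(1S,2S)-1,3-dihydroxy-1-(4-hydroxy-3-methoxyphenyl)propan-2-yl]oxy}-3,5-dimethoxybenzoic acid, via dilithium salt 18 (not isolated)
Conditions: LiOH, THF/MeOH/H2O (degassed), rt → 40 °C; then 1 M HCl to pH 3, 0 °C
Reagents that add atoms: lithium hydroxide, [Li+].[OH-]
Why: Saponification (acyl-oxygen cleavage) of the aryl methyl ester should proceed without touching C7 or C8, since neither centre is enolisable and β-aryl ether cleavage of the phenoxide needs far higher temperatures, and mild acidification then releases the acid.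

**Compound list**

1 | methoxyacetone (1-methoxypropan-2-one) | COCC(C)=O | starting material
2 | N,N-dimethylformamide dimethyl acetal | COC(OC)N(C)C | starting material
3 | (3Z)-4-(dimethylamino)-3-methoxybut-3-en-2-one | CN(C)/C=C(\OC)C(C)=O | intermediate
4 | potassium (3Z)-4-(dimethylamino)-3-methoxybuta-1,3-dien-2-olate | CN(C)/C=C(\OC)C(=C)[O-].[K+] | intermediate
5 | (1Z)-3-[(tert-butyldimethylsilyl)oxy]-2-methoxy-N,N-dimethylbuta-1,3-dien-1-amine | CN(C)/C=C(\OC)C(=C)O[Si](C)(C)C(C)(C)C | intermediate
6 | methyl (4R)-2,2-dimethyl-1,3-dioxolane-4-carboxylate | COC(=O)[C@H]1COC(C)(C)O1 | starting material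
7 | (4R)-N-methoxy-N,2,2-trimethyl-1,3-dioxolane-4-carboxamide | CON(C)C(=O)[C@H]1COC(C)(C)O1 | intermediate
8 | (2R)-2,3-dihydroxy-N-methoxy-N-methylpropanamide | CON(C)C(=O)[C@H](O)CO | intermediate
9 | (2R)-3-[(tert-butyldimethylsilyl)oxy]-2-hydroxy-N-methoxy-N-methylpropanamide | CON(C)C(=O)[C@H](O)CO[Si](C)(C)C(C)(C)C | intermediate
10 | methyl syringate (methyl 4-hydroxy-3,5-dimethoxybenzoate) | COC(=O)c1cc(OC)c(O)c(OC)c1 | starting material
11 | methyl 4-{[(2S)-3-[(tert-butyldimethylsilyl)oxy]-1-[methoxy(methyl)amino]-1-oxopropan-2-yl]oxy}-3,5-dimethoxybenzoate | CON(C)C(=O)[C@H](CO[Si](C)(C)C(C)(C)C)Oc1c(OC)cc(C(=O)OC)cc1OC | intermediate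
12 | bromomagnesium hemiaminal (tetrahedral adduct of ethynylmagnesium bromide and 11; hemiaminal carbon configuration undefined) | C#CC(O[Mg]Br)(N(C)OC)[C@H](CO[Si](C)(C)C(C)(C)C)Oc1c(OC)cc(C(=O)OC)cc1OC | intermediate
13 | methyl 4-{[(2S)-1-[(tert-butyldimethylsilyl)oxy]-3-oxopent-4-yn-2-yl]oxy}-3,5-dimethoxybenzoate | C#CC(=O)[C@H](CO[Si](C)(C)C(C)(C)C)Oc1c(OC)cc(C(=O)OC)cc1OC | intermediate
14 | methyl 4-{[(2S)-3-[(tert-butyldimethylsilyl)oxy]-1-{4-[(tert-butyldimethylsilyl)oxy]-6-(dimethylamino)-5-methoxycyclohexa-1,4-dien-1-yl}-1-oxopropan-2-yl]oxy}-3,5-dimethoxybenzoate (mixture at the aminated ring carbon) | CN(C)C1C(OC)=C(O[Si](C)(C)C(C)(C)C)CC=C1C(=O)[C@H](CO[Si](C)(C)C(C)(C)C)Oc2c(OC)cc(C(=O)OC)cc2OC | intermediate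
15 | methyl 4-{[(2S)-3-[(tert-butyldimethylsilyl)oxy]-1-{4-[(tert-butyldimethylsilyl)oxy]-3-methoxyphenyl}-1-oxopropan-2-yl]oxy}-3,5-dimethoxybenzoate | COc1cc(C(=O)[C@H](CO[Si](C)(C)C(C)(C)C)Oc2c(OC)cc(C(=O)OC)cc2OC)ccc1O[Si](C)(C)C(C)(C)C | intermediate
16 | methyl 4-{[(1S,2S)-3-[(tert-butyldimethylsilyl)oxy]-1-{4-[(tert-butyldimethylsilyl)oxy]-3-methoxyphenyl}-1-hydroxypropan-2-yl]oxy}-3,5-dimethoxybenzoate | COc1cc([C@H](O)[C@H](CO[Si](C)(C)C(C)(C)C)Oc2c(OC)cc(C(=O)OC)cc2OC)ccc1O[Si](C)(C)C(C)(C)C | intermediate
17 | methyl 4-{[(1S,2S)-1,3-dihydroxy-1-(4-hydroxy-3-methoxyphenyl)propan-2-yl]oxy}-3,5-dimethoxybenzoate | COc1cc([C@H](O)[C@H](CO)Oc2c(OC)cc(C(=O)OC)cc2OC)ccc1O | intermediate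
18 | dilithium phenolate carboxylate of the target | COc1cc([C@H](O)[C@H](CO)Oc2c(OC)cc(C(=O)[O-])cc2OC)ccc1[O-].[Li+].[Li+] | intermediate
19 | 4-{[(1S,2S)-1,3-dihydroxy-1-(4-hydroxy-3-methoxyphenyl)propan-2-yl]oxy}-3,5-dimethoxybenzoic acid | COc1cc([C@H](O)[C@H](CO)Oc2c(OC)cc(C(=O)O)cc2OC)ccc1O | target

**Step count**

Total: 11 steps. Longest linear sequence: 9 steps (6 → 19, steps 3 to 11); the diene branch (steps 1 and 2) joins at step 8.

**Steps most likely to fail**

1. Step 8 (Diels–Alder and aromatisation). The cycloaddition of the more hindered 2-methoxy diene may be sluggish. Dimethylamine may be lost early and add in conjugate fashion to unreacted ynone. C8 may epimerise through enolisation. The aryl silyl group may also be lost during the acid-induced elimination; in that case the phenol would be resilylated with TBSCl and imidazole before step 9. Fallback, setting out from Weinreb amide 11 and rejoining the route at ketone 15: ring A is not built but brought in intact. Commercial 4-bromo-2-methoxyphenol would be silylated (TBSCl, imidazole, CH2Cl2) to tert-butyl(4-bromo-2-methoxyphenoxy)dimethylsilane F1. This would be converted with Mg turnings in THF into {4-[(tert-butyldimethylsilyl)oxy]-3-methoxyphenyl}magnesium bromide F2. Addition of F2 to 11 at −20 °C should give the bromomagnesium hemiaminal F3, which on cold acidic quench should collapse to 15 (Weinreb ketone synthesis); steps 1, 2 and 7 are then not needed.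

2. Step 6 (Mitsunobu etherification). Substitution by the di-ortho-substituted phenol may be slow, so that elimination of the oxyphosphonium or alkylation of the hydrazide competes and conversion is low. Fallback, setting out from alcohol 9 and rejoining at 11: sulfonate activation and displacement instead of redox condensation. 9 would be converted (Tf2O, 2,6-lutidine, CH2Cl2, −78 °C) into (2R)-3-[(tert-butyldimethylsilyl)oxy]-1-[methoxy(methyl)amino]-1-oxopropan-2-yl trifluoromethanesulfonate F4. Methyl syringate 10 would be deprotonated with K2CO3 in MeCN to potassium 2,6-dimethoxy-4-(methoxycarbonyl)phenolate F5. SN2 displacement of F4 by F5 at −20 → 0 °C should give 11 with the same inversion.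

3. Step 9 (ketone reduction). Facial discrimination may be insufficient, with chelation-type delivery giving the erythro C7 epimer, or the basic hydride may enolise the ketone. Fallback, setting out from ketone 15 and rejoining at 16: the opposite epimer is made on purpose and then inverted. Chelation-controlled reduction with Zn(BH4)2 in Et2O at 0 °C should give the erythro alcohol methyl 4-{[(1R,2S)-3-[(tert-butyldimethylsilyl)oxy]-1-{4-[(tert-butyldimethylsilyl)oxy]-3-methoxyphenyl}-1-hydroxypropan-2-yl]oxy}-3,5-dimethoxybenzoate F6. Mitsunobu inversion at C7 with chloroacetic acid (PPh3, DIAD, toluene, 0 °C) should give the (1S,2S) chloroacetate F7. The chloroacetate would be removed with thiourea and NaHCO3 in EtOH, conditions under which the aryl silyl ether stays on and no phenoxide is formed next to the benzylic ester, to give 16.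

**Further compounds**

F1 | step 8 | tert-butyl(4-bromo-2-methoxyphenoxy)dimethylsilane | COc1cc(Br)ccc1O[Si](C)(C)C(C)(C)C
F2 | step 8 | {4-[(tert-butyldimethylsilyl)oxy]-3-methoxyphenyl}magnesium bromide | COc1cc([Mg]Br)ccc1O[Si](C)(C)C(C)(C)C
F3 | step 8 | bromomagnesium hemiaminal from F2 and 11 (hemiaminal carbon configuration undefined) | COc1cc(C(O[Mg]Br)(N(C)OC)[C@H](CO[Si](C)(C)C(C)(C)C)Oc2c(OC)cc(C(=O)OC)cc2OC)ccc1O[Si](C)(C)C(C)(C)C
F4 | step 6 | (2R)-3-[(tert-butyldimethylsilyl)oxy]-1-[methoxy(methyl)amino]-1-oxopropan-2-yl trifluoromethanesulfonate | CON(C)C(=O)[C@H](OS(=O)(=O)C(F)(F)F)CO[Si](C)(C)C(C)(C)C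
F5 | step 6 | potassium 2,6-dimethoxy-4-(methoxycarbonyl)phenolate | COC(=O)c1cc(OC)c([O-])c(OC)c1.[K+]
F6 | step 9 | methyl 4-{[(1R,2S)-3-[(tert-butyldimethylsilyl)oxy]-1-{4-[(tert-butyldimethylsilyl)oxy]-3-methoxyphenyl}-1-hydroxypropan-2-yl]oxy}-3,5-dimethoxybenzoate | COc1cc([C@@H](O)[C@H](CO[Si](C)(C)C(C)(C)C)Oc2c(OC)cc(C(=O)OC)cc2OC)ccc1O[Si](C)(C)C(C)(C)C
F7 | step 9 | methyl 4-{[(1S,2S)-3-[(tert-butyldimethylsilyl)oxy]-1-{4-[(tert-butyldimethylsilyl)oxy]-3-methoxyphenyl}-1-(chloroacetoxy)propan-2-yl]oxy}-3,5-dimethoxybenzoate | COc1cc([C@H](OC(=O)CCl)[C@H](CO[Si](C)(C)C(C)(C)C)Oc2c(OC)cc(C(=O)OC)cc2OC)ccc1O[Si](C)(C)C(C)(C)C
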